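Take the flask as it stands:

    E ⇌ D, rate k1*([E] - [D]/K1) per volume of the first phase (K1 = 1.7, k1 = 0.025 /s)
    L + E → L.E (k2 = 0.057 /M/s)
    L.E ⇌ X, rate k3*([L.E] - [X]/K3) per volume of the first phase (K3 = 3.5, k3 = 0.0017 /s)
    L.E → Z (k4 = 2.8 × 10⁻⁴ /s)
    E → Q (k5 = 2.0 × 10⁻⁴ /s)
    L.E ⇌ G (K6 = 0.45, k6 = 5.4 × 10⁻⁴ /s)
L 0.10 M; D 1.80 equiv; time 50 min; volume of the second phase over the first 1.0
1. how much L.E and X together there is at 50 min, in percent of the L charged
2. the change that raises the amount of L.E and X together at 50 min, in percent of the L charged most ("none" if none brings more than 2 percentage points) (blue / ochre / green / none)
3. amount of L.E and X together at 50 min, in percent of the L charged, after blue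
- blue: doubling the transfer coefficient of step 3, all else as stated
- ochre: doubling the amount of D, all else as stated
- green: doubling the transfer coefficient of step 1, all else as stated
- L.E is meant together with its X
- in the second phase: D, X; everything else is in the first
- charges count per volume of the first phase; a concentration in a rate is the amount of a species over the volume of its own phase; every rate counts per litre of the first phase
- run time (flask): 50 min

 Exchange of L.E with X runs faster than the loss to Z, and G relaxes in 6.64 min, so the ratios among the three forms can be frozen at their equilibrium values. X is then the resting state, and Z is fed by free L.E, the bare part of the pool. E is taken at its partition value with the charge of D as at the start, to give an estimate of the mean time at which L.E is born.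

bare share of the pool = 0.202

leak = 0.00339 /min, the leak constant, the rate constant of the loss to Z times the bare share

E at partition = 0.0667 M, so birth time = 4.39 min

start-up lag, the extra time fresh L.E stays bare = 5.16 min

L.E and X at 50 min = 71.1%

Nearly all of that lag comes from the X term, so blue cuts it to 2.71 min and gives 74.3%, a gain of 3.2 percentage points, more than the 2 points required. Ochre brings the birth forward, which ages the pool and costs about 0.53 points. Green changes little, because transfer of E is already faster than the birth. My answer is blue.

The forecast gives 71.3%, chooses blue and puts it at 75.7%, on the ground that “faster transfer moves L.E into the protected X pool sooner”.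

The simulation gives 71.8%, and blue is best at 75.0%, a gain of 3.2 points, against −0.29 points for ochre and −0.038 points for green.

The flask has not come to rest at 50 min, though 0.58% of the L remains. Left until 500 min, it holds 18.0% as L.E and X and 80.3% as Z. The leak carried on from 71.8% gives 15.6%, less than the computed amount.

Left until 80 min, the same flask should fall by the leak to 64.9%; the computed result is 66.5%.

The rate constants belong to no real substance.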